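**Plan**
- Retrosynthetic cuts, in this order: C4=C5 (ring-closing metathesis); C11–C12 together with O6–C12 (the lactone carbonyl C12 is CO); C10–C1 (aldol); O8–acyl (ester); C9–C10 (ethyl Grignard on a Weinreb amide); C7–C8 (allenylindium plus glyoxylate); C7–C11 (acetylide).
- Forward: the C5–C9 chain is built linearly from (S)-but-3-ene-1,2-diol, then the epoxy ester and the C1–C4 aldehyde are attached. The five-membered lactone is closed by carbonylation on the unprotected open chain, and the ten-membered ring is closed last.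
- Enabling feature: the hydroxyl on C6 and the ethynyl carbon C11 on C7 sit on adjacent stereocentres. Four of the five atoms of the α-methylene-γ-butyrolactone ring (O, C6, C7, C11) are therefore in place; CO supplies C12 and the alkyne terminus becomes the exocyclic C13. The cis-fused lactone then acts as the turn element for the ten-membered ring.
- Stereochemistry: C6 from the chiral pool; C7 and C8 by chirality transfer from a propargylic mesylate whose carbinol is set by Felkin–Anh addition; C10 and C1 by 1,4-induction from the C8 acyloxy group in an anti-aldol; the epoxide by Sharpless epoxidation; (Z)-C4=C5 by the ring.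

Key step: step 14

Assumption: carbons are numbered as in germacranolides (ring C1–C10 with C1 carbinol, C4=C5 alkene, C6 lactone carbinol, C8 ester carbinol, C9 ketone; C11 lactone α-carbon, C12 lactone carbonyl, C13 methylidene). The γ-hydroxy ketone 22 is taken to be in mobile equilibrium with its five-membered hemiketal.

Step 1
Reactants: 1 methyl (Z)-2-methylbut-2-enoate (methyl angelate)
Product: 2 (Z)-2-methylbut-2-en-1-ol
Conditions: iBu2AlH (2.2 equiv), CH2Cl2, −78 °C to 0 °C
Reagents that add atoms: none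
Why: Ester reduction with iBu2AlH at low temperature should deliver hydride 1,2 only and leave the (Z)-trisubstituted alkene unisomerised.

Step 2
Reactants: 2 (Z)-2-methylbut-2-en-1-ol
Product: 3 [(2S,3R)-2,3-dimethyloxiran-2-yl]methanol
Conditions: Ti(OiPr)4 (10 mol %), L-(+)-diethyl tartrate (12 mol %), tBuOOH, 4 Å molecular sieves, CH2Cl2, −20 °C
Reagents that add atoms: tert-butyl hydroperoxide, CC(C)(C)OO
Why: Sharpless asymmetric epoxidation, in which the L-(+)-tartrate complex delivers oxygen to the face of the allylic alcohol that gives the (2S,3R)-epoxide, while the stereospecific oxygen transfer keeps CH2OH and the C3 methyl cis.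

Step 3
Reactants: 3 [(2S,3R)-2,3-dimethyloxiran-2-yl]methanol
Product: 4 (2R,3R)-2,3-dimethyloxirane-2-carboxylic acid
Conditions: RuCl3 (2 mol %), NaIO4, CCl4/MeCN/H2O, rt
Reagents that add atoms: water, O; sodium periodate, [Na+].[O-]I(=O)(=O)=O
Why: Oxidation with RuO4 formed in situ should take the primary alcohol of a 2,3-epoxy alcohol to the acid without opening the epoxide, so both stereocentres are carried over (only the C2 descriptor changes).

Step 4
Reactants: 5 ethyl 4-methylpent-4-enoate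
Product: 6 4-methylpent-4-enal
Conditions: iBu2AlH (1.05 equiv), CH2Cl2, −78 °C
Reagents that add atoms: none
Why: Partial ester reduction, in which the tetrahedral aluminium hemiacetal is stable at −78 °C and releases the aldehyde only on work-up.

Step 5
Reactants: 7 (S)-but-3-ene-1,2-diol
Product: 8 (S)-3,4-bis(triethylsilyloxy)but-1-ene
Conditions: Et3SiCl, imidazole, CH2Cl2, 0 °C to rt
Reagents that add atoms: chlorotriethylsilane, CC[Si](Cl)(CC)CC
Why: Exhaustive silylation of both hydroxyls; the stereocentre (later C6) is not touched.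

Step 6
Reactants: 8 (S)-3,4-bis(triethylsilyloxy)but-1-ene
Product: 9 (S)-2-(triethylsilyloxy)but-3-enal
Conditions: (COCl)2, DMSO, CH2Cl2, −78 °C to −30 °C; then iPr2NEt, −78 °C
Reagents that add atoms: none
Why: Swern oxidation of a primary triethylsilyl ether, in which activated dimethyl sulfoxide cleaves only the less hindered primary O–Si bond and oxidises that carbon, while the cold hindered-base work-up should keep the α-silyloxy β,γ-unsaturated aldehyde from epimerising or conjugating.

Step 7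
Reactants: 9 (S)-2-(triethylsilyloxy)but-3-enal
Product: 10 (3R,4S)-4-(triethylsilyloxy)hex-5-en-1-yn-3-ol
Conditions: HC≡CMgBr, THF, −78 °C
Reagents that add atoms: ethynylmagnesium bromide, C#C[Mg]Br
Why: Felkin–Anh (polar, non-chelating) addition of the acetylide to the α-silyloxy aldehyde should favour the 3,4-anti alcohol and so fix the propargylic carbinol as 3R; the minor syn epimer is removed by chromatography.

Step 8
Reactants: 10 (3R,4S)-4-(triethylsilyloxy)hex-5-en-1-yn-3-ol
Product: 11 (3R,4S)-4-(triethylsilyloxy)hex-5-en-1-yn-3-yl methanesulfonate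
Conditions: MeSO2Cl, Et3N, CH2Cl2, −78 °C to −20 °C
Reagents that add atoms: methanesulfonyl chloride, CS(=O)(=O)Cl
Why: Sulfonylation at oxygen with retention gives the propargylic leaving group needed for the SN2' palladation.

Step 9
Reactants: 11 (3R,4S)-4-(triethylsilyloxy)hex-5-en-1-yn-3-yl methanesulfonate; 12 ethyl glyoxylate
Product: 14 ethyl (2R,3R,4S)-3-ethynyl-2-hydroxy-4-(triethylsilyloxy)hex-5-enoate, via allenylindium iodide methanesulfonate 13 (not isolated)
Conditions: Pd(dppf)Cl2 (5 mol %), InI (1.4 equiv), THF/HMPA 3:1, rt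
Reagents that add atoms: InI, [In]I (atoms only in intermediate 13)
Why: Marshall–Tamaru propargylation, in which zerovalent palladium displaces the mesylate anti-SN2', InI takes over the allenyl group with retention to give 13, and 13 adds to the aldehyde through a closed six-membered SE2' transition state with the aldehyde substituent turned away from the C6 group, so that C7 forms with net inversion of the mesylate centre and C8 with the anti relationship.

Step 10
Reactants: 14 ethyl (2R,3R,4S)-3-ethynyl-2-hydroxy-4-(triethylsilyloxy)hex-5-enoate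
Product: 16 (4R,5R,6S)-5-ethynyl-4-hydroxy-6-(triethylsilyloxy)oct-7-en-3-one, via Weinreb amide 15 (not isolated)
Conditions: MeNHOMe·HCl (3 equiv), EtMgBr (10 equiv), THF, −20 °C to 0 °C; aq NH4Cl
Reagents that add atoms: ethylmagnesium bromide, CC[Mg]Br; N,O-dimethylhydroxylamine hydrochloride, CNOC.Cl (atoms only in intermediate 15)
Why: One-pot Weinreb ketone synthesis, in which the magnesium amide of MeNHOMe converts the ester into 15 and the chelated tetrahedral adduct of 15 with EtMgBr resists over-addition, while the α-alkoxide and the acetylide formed in situ protect C8 and the alkyne.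

Step 11
Reactants: 16 (4R,5R,6S)-5-ethynyl-4-hydroxy-6-(triethylsilyloxy)oct-7-en-3-one; 4 (2R,3R)-2,3-dimethyloxirane-2-carboxylic acid
Product: 18 (4R,5R,6S)-5-ethynyl-3-oxo-6-(triethylsilyloxy)oct-7-en-4-yl (2R,3R)-2,3-dimethyloxirane-2-carboxylate, via mixed anhydride 17 (not isolated)
Conditions: 4, 2,4,6-Cl3C6H2COCl, Et3N, THF, rt; then 16, DMAP, toluene, 0 °C to rt
Reagents that add atoms: 2,4,6-trichlorobenzoyl chloride, O=C(Cl)c1c(Cl)cc(Cl)cc1Cl (atoms only in intermediate 17)
Why: Yamaguchi esterification, in which DMAP transfers the epoxy acyl group from the unshielded carbonyl of the mixed anhydride to the hindered C8 hydroxyl; the acid has no α-hydrogen and the short, cold reaction should leave C8 unepimerised.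

Step 12
Reactants: 18 (4R,5R,6S)-5-ethynyl-3-oxo-6-(triethylsilyloxy)oct-7-en-4-yl (2R,3R)-2,3-dimethyloxirane-2-carboxylate; 6 4-methylpent-4-enal
Product: 21 (3S,4R,5R,7S,8S)-4-ethynyl-8-hydroxy-7,11-dimethyl-6-oxo-3-(triethylsilyloxy)dodeca-1,11-dien-5-yl (2R,3R)-2,3-dimethyloxirane-2-carboxylate, via enol borinate 19 (not isolated), via boron aldolate 20 (not isolated)
Conditions: Cy2BCl, Me2NEt, Et2O, −78 °C to 0 °C; then 6, −78 °C to −20 °C; then MeOH, pH 7 buffer, H2O2, 0 °C
Reagents that add atoms: chlorodicyclohexylborane, ClB(C1CCCCC1)C1CCCCC1 (atoms only in intermediates 19 and 20)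
Why: Paterson anti-aldol of an α-acyloxy ethyl ketone, in which Cy2BCl/Me2NEt gives the (E)-enol borinate on the ethyl side and its chair transition state gives the C10/C1 anti pair, while the C8 acyloxy group (C8–H eclipsing the enolate, formyl hydrogen bonded to the ester carbonyl) should direct the aldehyde to the face that sets 10S and 1S.

Step 13
Reactants: 21 (3S,4R,5R,7S,8S)-4-ethynyl-8-hydroxy-7,11-dimethyl-6-oxo-3-(triethylsilyloxy)dodeca-1,11-dien-5-yl (2R,3R)-2,3-dimethyloxirane-2-carboxylate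
Product: 22 (3S,4S,5R,7S,8S)-4-ethynyl-3,8-dihydroxy-7,11-dimethyl-6-oxododeca-1,11-dien-5-yl (2R,3R)-2,3-dimethyloxirane-2-carboxylate
Conditions: HF·pyridine, pyridine, THF, 0 °C
Reagents that add atoms: none
Why: Fluoride-mediated desilylation of the secondary triethylsilyl ether under buffered, weakly acidic conditions that should leave the epoxy ester and the β-hydroxy ketone intact and avoid a base-induced 1,3-acyl shift.

Step 14
Reactants: 22 (3S,4S,5R,7S,8S)-4-ethynyl-3,8-dihydroxy-7,11-dimethyl-6-oxododeca-1,11-dien-5-yl (2R,3R)-2,3-dimethyloxirane-2-carboxylate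
Product: 23 (1R,3S,4S)-1-[(2S,3S)-2-ethenyl-4-methylidene-5-oxooxolan-3-yl]-4-hydroxy-3,7-dimethyl-2-oxooct-7-en-1-yl (2R,3R)-2,3-dimethyloxirane-2-carboxylate
Conditions: PdI2 (10 mol %), PBu3 (20 mol %), CO (7 atm), MeCN, 75 °C
Reagents that add atoms: carbon monoxide, [C-]#[O+]
Why: PdI2(PBu3)2, the C6 hydroxyl and CO should form an alkoxycarbonylpalladium iodide (divalent palladium, HI set free); the ethynyl group on C7 then inserts syn into the Pd–C(=O)O bond, which forms the C11–C12 bond and closes the lactone, and protonolysis of the exocyclic vinylpalladium by HI gives the methylidene C13 and returns the catalyst. The closest known reaction type is the palladium-catalysed cyclocarbonylation of but-3-yn-1-ols (for example 2-ethynylcyclohexanols) to α-methylene-γ-butyrolactones. The one ring that is closed forms in the 5-exo-dig mode. No stereocentre is created: the cis ring fusion is fixed by the C6 and C7 configurations set in steps 5, 7 and 9, and a cis-fused five-membered lactone is unstrained. The step needs chemoselectivity for the C6 hydroxyl over the C1 hydroxyl and for the alkyne over both alkenes; this is secured because only O6 reaches C11 through a five-membered ring (O8, the other homopropargylic oxygen, is acylated) and because alkynes insert into the alkoxycarbonyl–palladium bond far faster than unactivated alkenes. The medium is neutral, so the epoxide, the β-hydroxy ketone and the epimerisable C8 and C10 centres should survive.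

Step 15
Reactants: 23 (1R,3S,4S)-1-[(2S,3S)-2-ethenyl-4-methylidene-5-oxooxolan-3-yl]-4-hydroxy-3,7-dimethyl-2-oxooct-7-en-1-yl (2R,3R)-2,3-dimethyloxirane-2-carboxylate
Product: 24 (3aS,4R,6S,7S,10Z,11aS)-7-hydroxy-6,10-dimethyl-3-methylidene-2,5-dioxo-2,3,3a,4,5,6,7,8,9,11a-decahydrocyclodeca[b]furan-4-yl (2R,3R)-2,3-dimethyloxirane-2-carboxylate (CNP0149149.1)
Conditions: second-generation Grubbs catalyst (10 mol %), toluene (1 mM), 80 °C
Reagents that add atoms: none
Why: Ring-closing metathesis between the vinyl group on C6 and the 1,1-disubstituted alkene, in which the cis-fused lactone holds C5 and C8 on one face as a turn element, the ten-membered ring should favour the less strained (Z)-trisubstituted alkene, loss of ethene drives the closure, and the electron-poor methylidene lactone should stay out of the metathesis.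

**Compound list**
1 | methyl (Z)-2-methylbut-2-enoate (methyl angelate) | C/C=C(/C)C(=O)OC | starting material
2 | (Z)-2-methylbut-2-en-1-ol | C/C=C(/C)CO | intermediate
3 | [(2S,3R)-2,3-dimethyloxiran-2-yl]methanol | OC[C@]1(C)O[C@@H]1C | intermediate
4 | (2R,3R)-2,3-dimethyloxirane-2-carboxylic acid | OC(=O)[C@]1(C)O[C@@H]1C | intermediate
5 | ethyl 4-methylpent-4-enoate | CCOC(=O)CCC(C)=C | starting material
6 | 4-methylpent-4-enal | O=CCCC(C)=C | intermediate
7 | (S)-but-3-ene-1,2-diol | OC[C@@H](O)C=C | starting material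
8 | (S)-3,4-bis(triethylsilyloxy)but-1-ene | CC[Si](CC)(CC)OC[C@@H](O[Si](CC)(CC)CC)C=C | intermediate
9 | (S)-2-(triethylsilyloxy)but-3-enal | O=C[C@@H](O[Si](CC)(CC)CC)C=C | intermediate
10 | (3R,4S)-4-(triethylsilyloxy)hex-5-en-1-yn-3-ol | C#C[C@@H](O)[C@@H](O[Si](CC)(CC)CC)C=C | intermediate
11 | (3R,4S)-4-(triethylsilyloxy)hex-5-en-1-yn-3-yl methanesulfonate | C#C[C@@H](OS(C)(=O)=O)[C@@H](O[Si](CC)(CC)CC)C=C | intermediate
12 | ethyl glyoxylate (ethyl 2-oxoacetate) | CCOC(=O)C=O | starting material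
13 | [(aR,4S)-4-(triethylsilyloxy)hexa-1,2,5-trien-1-yl]indium iodide methanesulfonate | I[In](OS(C)(=O)=O)C=[C@]=C[C@@H](O[Si](CC)(CC)CC)C=C | intermediate
14 | ethyl (2R,3R,4S)-3-ethynyl-2-hydroxy-4-(triethylsilyloxy)hex-5-enoate | C=C[C@H](O[Si](CC)(CC)CC)[C@H](C#C)[C@@H](O)C(=O)OCC | intermediate
15 | (2R,3R,4S)-3-ethynyl-2-hydroxy-N-methoxy-N-methyl-4-(triethylsilyloxy)hex-5-enamide | C=C[C@H](O[Si](CC)(CC)CC)[C@H](C#C)[C@@H](O)C(=O)N(C)OC | intermediate
16 | (4R,5R,6S)-5-ethynyl-4-hydroxy-6-(triethylsilyloxy)oct-7-en-3-one | C=C[C@H](O[Si](CC)(CC)CC)[C@H](C#C)[C@@H](O)C(=O)CC | intermediate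
17 | (2R,3R)-2,3-dimethyloxirane-2-carboxylic 2,4,6-trichlorobenzoic anhydride | O=C(OC(=O)[C@]1(C)O[C@@H]1C)c1c(Cl)cc(Cl)cc1Cl | intermediate
18 | (4R,5R,6S)-5-ethynyl-3-oxo-6-(triethylsilyloxy)oct-7-en-4-yl (2R,3R)-2,3-dimethyloxirane-2-carboxylate | C=C[C@H](O[Si](CC)(CC)CC)[C@H](C#C)[C@@H](OC(=O)[C@]1(C)O[C@@H]1C)C(=O)CC | intermediate
19 | (2E,4R,5R,6S)-3-(dicyclohexylboryloxy)-5-ethynyl-6-(triethylsilyloxy)octa-2,7-dien-4-yl (2R,3R)-2,3-dimethyloxirane-2-carboxylate | C=C[C@H](O[Si](CC)(CC)CC)[C@H](C#C)[C@@H](OC(=O)[C@]1(C)O[C@@H]1C)/C(OB(C1CCCCC1)C1CCCCC1)=C\C | intermediate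
20 | (3S,4R,5R,7S,8S)-8-(dicyclohexylboryloxy)-4-ethynyl-7,11-dimethyl-6-oxo-3-(triethylsilyloxy)dodeca-1,11-dien-5-yl (2R,3R)-2,3-dimethyloxirane-2-carboxylate | C=C[C@H](O[Si](CC)(CC)CC)[C@H](C#C)[C@@H](OC(=O)[C@]1(C)O[C@@H]1C)C(=O)[C@@H](C)[C@@H](OB(C1CCCCC1)C1CCCCC1)CCC(C)=C | intermediate
21 | (3S,4R,5R,7S,8S)-4-ethynyl-8-hydroxy-7,11-dimethyl-6-oxo-3-(triethylsilyloxy)dodeca-1,11-dien-5-yl (2R,3R)-2,3-dimethyloxirane-2-carboxylate | C=C[C@H](O[Si](CC)(CC)CC)[C@H](C#C)[C@@H](OC(=O)[C@]1(C)O[C@@H]1C)C(=O)[C@@H](C)[C@@H](O)CCC(C)=C | intermediate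
22 | (3S,4S,5R,7S,8S)-4-ethynyl-3,8-dihydroxy-7,11-dimethyl-6-oxododeca-1,11-dien-5-yl (2R,3R)-2,3-dimethyloxirane-2-carboxylate | C=C[C@H](O)[C@H](C#C)[C@@H](OC(=O)[C@]1(C)O[C@@H]1C)C(=O)[C@@H](C)[C@@H](O)CCC(C)=C | intermediate
23 | (1R,3S,4S)-1-[(2S,3S)-2-ethenyl-4-methylidene-5-oxooxolan-3-yl]-4-hydroxy-3,7-dimethyl-2-oxooct-7-en-1-yl (2R,3R)-2,3-dimethyloxirane-2-carboxylate | C=C1C(=O)O[C@@H](C=C)[C@H]1[C@@H](OC(=O)[C@]2(C)O[C@@H]2C)C(=O)[C@@H](C)[C@@H](O)CCC(C)=C | intermediate
24 | (3aS,4R,6S,7S,10Z,11aS)-7-hydroxy-6,10-dimethyl-3-methylidene-2,5-dioxo-2,3,3a,4,5,6,7,8,9,11a-decahydrocyclodeca[b]furan-4-yl (2R,3R)-2,3-dimethyloxirane-2-carboxylate | C=C1C(=O)O[C@H]2/C=C(/C)CC[C@H](O)[C@H](C)C(=O)[C@H](OC(=O)[C@]3(C)O[C@@H]3C)[C@@H]12 | target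

**Step count and risks**
Total step count: 15. Longest linear sequence: 11 (steps 5 to 15).

Steps most likely to fail:

1. Step 15 (ring-closing metathesis). Intermolecular metathesis to oligomers may outrun closure of the strained ten-membered ring, or the ruthenium carbene may fail to engage the 1,1-disubstituted alkene. Fallback (ten-membered ring first, lactone last): it sets out from 21 and comes back at 24. The alkyne of 21 is masked with Co2(CO)8 (CH2Cl2, rt) as the hexacarbonyldicobalt complex F1. Ring-closing metathesis of F1 (second-generation Grubbs catalyst, CH2Cl2, 40 °C, high dilution), now on a lactone-free and more flexible chain, should give the macrocyclic cobalt complex F2. Oxidative decomplexation with (NH4)2Ce(NO3)6 (acetone, −20 °C) frees the macrocyclic alkyne F3, and HF·pyridine gives the macrocyclic diol F4. The cyclocarbonylation of step 14, run on F4, then closes the lactone as the last event and gives 24.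

2. Step 9 (allenylindium addition). The propargyl/allenyl metal species may lose the neighbouring silyloxy group by β-elimination, or chelation of indium by the glyoxylate ester may erode the anti selectivity. Fallback (isolable allenylboronate, addition without a polar metal): it sets out from 10 and comes back at 14. Alcohol 10 and methyl chloroformate/pyridine give the methyl carbonate F5. Anti-SN2' borylation of F5 with B2pin2 (CuOtBu/Xantphos cat., THF, rt) gives the allenylboronate F6, which has the same axial sense as 13. F6 and 12 in toluene should react through the closed six-membered transition state to the boronate ester F7, which is hydrolysed on work-up to 14.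

3. Step 12 (anti-aldol directed by the epoxy ester). The chloroborane may open the epoxide, or the epoxy ester may give a weaker facial bias than the benzoate for which this aldol is established. Fallback (benzoate as director, ester exchange afterwards): it sets out from 16 and comes back at 22. Benzoylation of 16 (PhCOCl, pyridine, DMAP) gives the benzoate F8. Cy2BCl/Me2NEt converts F8 into the enol borinate F9, aldehyde 6 gives the boron aldolate F10, and oxidative work-up gives the aldol F11. Et3SiOTf/2,6-lutidine gives the bis-silyl ether F12, and K2CO3/MeOH at 0 °C removes the benzoate to give the α-hydroxy ketone F13. Yamaguchi esterification of F13 with mixed anhydride 17 gives the epoxy ester F14, and HF·pyridine removes both silyl groups to give 22.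

**Further compounds**
F1 | step 15 | hexacarbonyldicobalt complex of the alkyne of 21 | C=C[C@H](O[Si](CC)(CC)CC)[C@H](C12[CH]3[Co]1(=C=O)(=C=O)(=C=O)[Co]23(=C=O)(=C=O)=C=O)[C@@H](OC(=O)[C@]4(C)O[C@@H]4C)C(=O)[C@@H](C)[C@@H](O)CCC(C)=C
F2 | step 15 | hexacarbonyldicobalt complex of the alkyne of F3 | C/C1=C/[C@H](O[Si](CC)(CC)CC)[C@H](C23[CH]4[Co]2(=C=O)(=C=O)(=C=O)[Co]34(=C=O)(=C=O)=C=O)[C@@H](OC(=O)[C@]5(C)O[C@@H]5C)C(=O)[C@@H](C)[C@@H](O)CC1
F3 | step 15 | (1R,2R,3S,4Z,8S,9S)-2-ethynyl-8-hydroxy-5,9-dimethyl-10-oxo-3-(triethylsilyloxy)cyclodec-4-en-1-yl (2R,3R)-2,3-dimethyloxirane-2-carboxylate | C/C1=C/[C@H](O[Si](CC)(CC)CC)[C@H](C#C)[C@@H](OC(=O)[C@]2(C)O[C@@H]2C)C(=O)[C@@H](C)[C@@H](O)CC1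
F4 | step 15 | (1R,2S,3S,4Z,8S,9S)-2-ethynyl-3,8-dihydroxy-5,9-dimethyl-10-oxocyclodec-4-en-1-yl (2R,3R)-2,3-dimethyloxirane-2-carboxylate | C/C1=C/[C@H](O)[C@H](C#C)[C@@H](OC(=O)[C@]2(C)O[C@@H]2C)C(=O)[C@@H](C)[C@@H](O)CC1
F5 | step 9 | (3R,4S)-4-(triethylsilyloxy)hex-5-en-1-yn-3-yl methyl carbonate | C#C[C@@H](OC(=O)OC)[C@@H](O[Si](CC)(CC)CC)C=C
F6 | step 9 | 4,4,5,5-tetramethyl-2-[(aR,4S)-4-(triethylsilyloxy)hexa-1,2,5-trien-1-yl]-1,3,2-dioxaborolane | CC1(C)OB(OC1(C)C)C=[C@]=C[C@@H](O[Si](CC)(CC)CC)C=C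
F7 | step 9 | ethyl (2R,3R,4S)-3-ethynyl-2-[(4,4,5,5-tetramethyl-1,3,2-dioxaborolan-2-yl)oxy]-4-(triethylsilyloxy)hex-5-enoate | C=C[C@H](O[Si](CC)(CC)CC)[C@H](C#C)[C@@H](OB1OC(C)(C)C(C)(C)O1)C(=O)OCC
F8 | step 12 | (4R,5R,6S)-5-ethynyl-3-oxo-6-(triethylsilyloxy)oct-7-en-4-yl benzoate | C=C[C@H](O[Si](CC)(CC)CC)[C@H](C#C)[C@@H](OC(=O)c1ccccc1)C(=O)CC
F9 | step 12 | (2E,4R,5R,6S)-3-(dicyclohexylboryloxy)-5-ethynyl-6-(triethylsilyloxy)octa-2,7-dien-4-yl benzoate | C=C[C@H](O[Si](CC)(CC)CC)[C@H](C#C)[C@@H](OC(=O)c1ccccc1)/C(OB(C1CCCCC1)C1CCCCC1)=C\C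
F10 | step 12 | (3S,4R,5R,7S,8S)-8-(dicyclohexylboryloxy)-4-ethynyl-7,11-dimethyl-6-oxo-3-(triethylsilyloxy)dodeca-1,11-dien-5-yl benzoate | C=C[C@H](O[Si](CC)(CC)CC)[C@H](C#C)[C@@H](OC(=O)c1ccccc1)C(=O)[C@@H](C)[C@@H](OB(C1CCCCC1)C1CCCCC1)CCC(C)=C
F11 | step 12 | (3S,4R,5R,7S,8S)-4-ethynyl-8-hydroxy-7,11-dimethyl-6-oxo-3-(triethylsilyloxy)dodeca-1,11-dien-5-yl benzoate | C=C[C@H](O[Si](CC)(CC)CC)[C@H](C#C)[C@@H](OC(=O)c1ccccc1)C(=O)[C@@H](C)[C@@H](O)CCC(C)=C
F12 | step 12 | (3S,4R,5R,7S,8S)-4-ethynyl-7,11-dimethyl-6-oxo-3,8-bis(triethylsilyloxy)dodeca-1,11-dien-5-yl benzoate | C=C[C@H](O[Si](CC)(CC)CC)[C@H](C#C)[C@@H](OC(=O)c1ccccc1)C(=O)[C@@H](C)[C@@H](O[Si](CC)(CC)CC)CCC(C)=C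
F13 | step 12 | (3S,4R,5R,7S,8S)-4-ethynyl-5-hydroxy-7,11-dimethyl-3,8-bis(triethylsilyloxy)dodeca-1,11-dien-6-one | C=C[C@H](O[Si](CC)(CC)CC)[C@H](C#C)[C@@H](O)C(=O)[C@@H](C)[C@@H](O[Si](CC)(CC)CC)CCC(C)=C
F14 | step 12 | (3S,4R,5R,7S,8S)-4-ethynyl-7,11-dimethyl-6-oxo-3,8-bis(triethylsilyloxy)dodeca-1,11-dien-5-yl (2R,3R)-2,3-dimethyloxirane-2-carboxylate | C=C[C@H](O[Si](CC)(CC)CC)[C@H](C#C)[C@@H](OC(=O)[C@]1(C)O[C@@H]1C)C(=O)[C@@H](C)[C@@H](O[Si](CC)(CC)CC)CCC(C)=C
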